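## Analysis of the target

- Labdane numbering is used throughout. Ring A is C1–C5 plus C10, ring B is C5–C10. C4 carries the geminal methyls C18/C19, C8 the methyl C17, C10 the angular methyl C20, and C9 the chain C11–C15 with methyl C16 on C13. β is the face on which C20 sits and α the opposite face; before C20 exists, β is the face of the C9–O bond.
- The target 26 is a trans-fused decalin (H5 α, C20 β) with six stereocentres (C2, C3, C5, C8, C9, C10) and an (E)-trisubstituted methyl enoate at the chain end.
- C9 is a tertiary carbinol wedged between the methine C8 and the quaternary C10. Its oxygen is β and equatorial, cis to both H8 and C20, so the chain and the C8 methyl are α.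
- Ring A holds a cis-2α,3α-diol next to the quaternary C4, on the face opposite C20.
- Sensitive points are the tertiary C9–OH (ionisation under acid, addition to C13 of the enoate under base), the enoate (isomerisation, saponification) and the free diol.
- The difficulty is the run of congested carbons C4–C5–C10–C9–C8. Three are fully substituted, and the adjacent pair C9/C10 must be set relative to each other and to C8 and C5.
- The strategy rests on ring B. Its six carbons, with the C8 methyl and an oxygen at C6, are a masked 4-alkylphenol whose para carbon is C9. Oxidative dearomatisation can therefore make the C9–O bond, and the new oxygen, being cis to H8 and C20, can then deliver both.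

## Retrosynthetic reasoning

**C2–O and C3–O (26 ⇒ 25).** The cis-diol is removed first and traced to the C2=C3 olefin of 25. Ring A then needs no late oxygen protection, and the rigid decalin decides the face, because the axial C20 and 4β methyls cover the β face. The forward step must add two oxygens cis and α and must prefer the ring olefin over the conjugated C13=C14 bond.

**C13=C14 (25 ⇒ 24 ⇒ 23).** The enoate is cut at its double bond to the methyl ketone 24 and a two-carbon phosphonate; 24 is traced to the amide 23, whose carbonyl is C13. C13 is the carbonyl the key step leaves behind. The forward steps must stop methyl addition at the ketone and give the E geometry without letting the C9 alkoxide add to C13.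

**C2=C3 (23 ⇒ 22 ⇒ 21 ⇒ 20 ⇒ 19).** The olefin is traced through enol triflate 22 to the C3 ketone 21, and from there through alcohol 20 to silyl ether 19. C3 carries oxygen only because the ring A closure leaves it there and because it is the stereochemical reference for C9; its S sense is immaterial to 26. C4 is quaternary, so the ketone enolises one way only and the olefin position is certain. Ionisation at C3 next to the gem-dimethyl group, which invites ring contraction, is avoided.

**C6–O (19 ⇒ 18 ⇒ 17 ⇒ 16).** The C6 methylene is traced through olefin 18 and enol triflate 17 to the C6 ketone of 16. This ketone is what remains of the phenol oxygen. It must go under conditions that spare the tertiary alcohol, which rules out strongly acidic or forcing basic reductions.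

**C10–C20 (16 ⇒ 15).** Removing the angular methyl leaves enone 15 with C10 as the β-carbon. The forward reaction must add methyl to a tetrasubstituted enone carbon on the face of O9. The neighbouring C9 hydroxyl is the handle for this, and the C6 ketone lets C5 settle trans afterwards.

**C7–H and C8–H (15 ⇒ 14).** Restoring the C7=C8 unsaturation gives dienone 14. Hydrogen must be delivered to C7=C8 from the hydroxyl face and not to C5=C10. This reduction must precede the methylation, because methyl would otherwise add to C8.

**C13–N (14 ⇒ 13).** The amide is traced to spirolactone 13. Opening the lactone with an amine frees the C9 hydroxyl for the two directed steps and keeps C13 as an acyl group that can become the methyl ketone.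

**C9–O (13 ⇒ 12), the key disconnection.** Cutting the lactone C9–O bond and restoring aromaticity gives phenol acid 12. No other single cut in ring B removes the tertiary carbinol so cheaply: the arene supplies all six ring B carbons, the C8 methyl and the C11–C13 arm, and the forward step forms one C–O bond para to the phenol. That step creates C9 without facial control; C3 makes the C9 epimers diastereomers that can be separated.

**Protecting groups and C4–C5 (12 ⇒ 10 ⇒ 9 ⇒ 8 ⇒ 7).** 12 is 10 with the ester and methyl ether cleaved, and the silyl ether comes from alcohol 9. Ring A is cut at C4–C5: the tetralin arises from epoxide 8 by attack of C5 on C4, and 8 from olefin 7. This cut gives the gem-dimethyl carbon, ring A and the C3 stereocentre in one operation, and C5 is the only free position ortho to the tether.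

**C9–C11 and C1–C2 (7 ⇒ 5 + 6; 5 ⇒ 4 + 3; 4 ⇒ 2 ⇒ 1).** The arm is detached at the aryl–alkyl bond (bromide 5 and zinc reagent 6). The homoprenyl chain is detached at the benzylic C1–C2 bond (magnesium reagent 4 from 2, with 3). Bromide 2 comes from anisole 1, whose bromine and two equivalent methyls already mark C9, C8 and C1.

## Alternatives that were turned down

**Alternative 1:** cathodic ketyl–olefin closure of ring B.
- Disconnection: C8–C9.
- Forward key step: one-electron reduction of the C9 ketone of the ring A seco-ketone A2 gives a ketyl that adds 6-exo to C8 of the terminal C8=C17 olefin, giving A1.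
- For: C8 and C9 are set in one step with C20 already in place. No attack at crowded C10 is needed, no C6 oxygen has to be removed, and the chain is carried complete. On these points it is stronger than the chosen route, which spends steps 11 to 14 on C20 and C6.
- Against: A2 is a cyclohexane with a quaternary C10 next to the C5 stereocentre, and it needs an asymmetric synthesis at least as long as that of 12. Its ketone is neopentyl, and the ketyl must add to an unactivated olefin in the slower six-membered mode, so simple reduction and pinacol coupling compete. The C9 configuration (oxygen cis to C20, bulky chain axial) and that of C8 are left to the transition state with no directing element.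
- Comparison: the chosen strategy reaches its precursor in seven steps from a commercial anisole and derives C8 and C10 from the C9 oxygen.

**Alternative 2:** hydroxyl-tethered radical delivers the angular methyl.
- Disconnection: C10–C20.
- Forward key step: the (bromomethyl)silyl ether A4 gives, with a tin hydride, an α-silyl radical that adds 5-exo to C10 of the C1=C10–C2=O enone, giving siloxane A3.
- For: intramolecular delivery guarantees the cis relation of O9 and C20 whatever the crowding, which is more reliable than the intermolecular methyl transfer of step 11. The C2 ketone of A3 is also a handle for the diol.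
- Against: the key step makes one C–C bond and one stereocentre. A4 already contains C8, the C9 carbinol and a hindered tertiary silyl ether, so the real problem is pushed into the precursor. Desilylation and oxygenation at neopentyl C3 are still needed.
- Comparison: the chosen strategy creates C9 in its key step and uses the same oxygen for C20. The tether idea is kept as the reserve for step 11 (F5, F6).

**Alternative 3:** vinylcyclohexene Diels–Alder with an acetoxycrotonate.
- Disconnection: C7–C8 and C9–C10.
- Forward key step: diene A6 and dienophile A7 combine under a Lewis acid or high pressure to give A5.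
- For: it is the most convergent. Two C–C bonds and three stereocentres (C8, C9, C10) form at once, which is more bond-forming power than the single C–O bond and single stereocentre of the chosen key step.
- Against: the diene terminus C10 is fully substituted and the reactive s-cis form is strained by the C4 gem-dimethyl group and C20. The dienophile is trisubstituted and deactivated by its acyloxy donor. Vicinal quaternary centres must form in the cycloaddition, and exo/endo and facial selectivity rest only on the remote C3 silyloxy group. A5 keeps a C5=C6 olefin whose hydrogenation next to C4 must give the trans fusion, and it holds only C11 of the side chain, so four carbons must be added at a neopentyl position.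
- Comparison: the chosen route has C11–C13 in place from step 3 and sets the ring fusion by equilibration.

Key step: step 8

Remark on the chemistry: zinc reagent 6 is taken as the commercial THF solution and the L-fructose-derived epoxidation ketone as available; the S configuration at C3 is a resolving handle only and is erased in step 16.

## Route

Step 1
Reactants: 1 4-bromo-3,5-dimethylanisole
Product: 2 2-bromo-1-(bromomethyl)-5-methoxy-3-methylbenzene
Conditions: NBS (1 equiv), AIBN (cat.), PhCF3, 80 °C
Reagents that add atoms: N-bromosuccinimide, O=C1CCC(=O)N1Br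
Why: Radical benzylic bromination (Wohl–Ziegler); the two methyl groups are equivalent, so one equivalent of NBS should give mainly the monobromide. The nonpolar solvent and radical initiator suppress ring bromination of the anisole.

Step 2
Reactants: 2 2-bromo-1-(bromomethyl)-5-methoxy-3-methylbenzene, 3 prenyl chloride (1-chloro-3-methylbut-2-ene)
Product: 5 2-bromo-5-methoxy-1-methyl-3-(4-methylpent-3-en-1-yl)benzene, via benzylic Grignard reagent 4 (not isolated)
Conditions: Mg, Et2O, 0 °C; then 3, Li2CuCl4 (cat.), THF, –20 °C to rt
Reagents that add atoms: magnesium, [Mg] (stays in 4 only)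
Why: Magnesium inserts into the benzylic C–Br bond far faster than into the aryl C–Br bond. Copper-catalysed allylic substitution of the Grignard reagent on the primary allylic chloride should occur at the unhindered CH2 terminus (SN2, not SN2'), forming the C1–C2 bond.

Step 3
Reactants: 5 2-bromo-5-methoxy-1-methyl-3-(4-methylpent-3-en-1-yl)benzene, 6 (3-ethoxy-3-oxopropyl)zinc bromide
Product: 7 ethyl 3-[4-methoxy-2-methyl-6-(4-methylpent-3-en-1-yl)phenyl]propanoate
Conditions: Pd(OAc)2 (cat.), SPhos (cat.), THF, 50 °C
Reagents that add atoms: none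
Why: Negishi coupling of a primary alkylzinc halide with a di-ortho-substituted aryl bromide forms the C9–C11 bond. The bulky biarylphosphine favours reductive elimination over β-hydride elimination, and the ester and olefin are inert to the organozinc.

Step 4
Reactants: 7 ethyl 3-[4-methoxy-2-methyl-6-(4-methylpent-3-en-1-yl)phenyl]propanoate
Product: 8 ethyl 3-[2-{2-[(2S)-3,3-dimethyloxiran-2-yl]ethyl}-4-methoxy-6-methylphenyl]propanoate
Conditions: L-fructose-derived Shi ketone (cat.), Oxone (2KHSO5·KHSO4·K2SO4), K2CO3, Bu4NHSO4, MeCN/CH2(OMe)2/aq. buffer pH 10.5, 0 °C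
Reagents that add atoms: potassium peroxymonosulfate (active part of Oxone), [K+].[O-]S(=O)(=O)OO
Why: Shi epoxidation of a trisubstituted olefin by the chiral dioxirane formed in situ. The L-fructose-derived ketone, the enantiomer of the common D-fructose-derived one, should give the (S)-epoxide through the spiro transition state; the basic buffer limits Baeyer–Villiger loss of the ketone.

Step 5
Reactants: 8 ethyl 3-[2-{2-[(2S)-3,3-dimethyloxiran-2-yl]ethyl}-4-methoxy-6-methylphenyl]propanoate
Product: 9 ethyl 3-[(6S)-6-hydroxy-4-methoxy-2,5,5-trimethyl-5,6,7,8-tetrahydronaphthalen-1-yl]propanoate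
Conditions: SnCl4, CH2Cl2, –78 °C
Reagents that add atoms: none
Why: Lewis-acid epoxide–arene cyclisation (intramolecular Friedel–Crafts alkylation). The epoxide opens at its tertiary carbon C4 and is captured 6-endo by C5, the only free position ortho to the tether, which is activated by the ortho methoxy and para methyl groups. The C3–O bond is untouched, so C3 stays S.

Step 6
Reactants: 9 ethyl 3-[(6S)-6-hydroxy-4-methoxy-2,5,5-trimethyl-5,6,7,8-tetrahydronaphthalen-1-yl]propanoate
Product: 10 ethyl 3-[(6S)-6-(tert-butyldimethylsilyloxy)-4-methoxy-2,5,5-trimethyl-5,6,7,8-tetrahydronaphthalen-1-yl]propanoate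
Conditions: TBSOTf, 2,6-lutidine, CH2Cl2, 0 °C
Reagents that add atoms: tert-butyldimethylsilyl trifluoromethanesulfonate, CC(C)(C)[Si](C)(C)OS(=O)(=O)C(F)(F)F
Why: Silyl ether formation; the silyl triflate is needed for the hindered neopentyl secondary alcohol. The ether protects C3–OH through the base- and organometal-mediated steps that follow.

Step 7
Reactants: 10 ethyl 3-[(6S)-6-(tert-butyldimethylsilyloxy)-4-methoxy-2,5,5-trimethyl-5,6,7,8-tetrahydronaphthalen-1-yl]propanoate
Product: 12 3-[(6S)-6-(tert-butyldimethylsilyloxy)-4-hydroxy-2,5,5-trimethyl-5,6,7,8-tetrahydronaphthalen-1-yl]propanoic acid, via phenol ethyl ester 11 (not isolated)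
Conditions: NaSEt, DMF, 120 °C; then aq. NaOH, 50 °C; aq. HCl work-up
Reagents that add atoms: sodium hydroxide, [Na+].[OH-]
Why: SN2 demethylation of the aryl methyl ether by thiolate in a dipolar aprotic solvent, then saponification of the ethyl ester in the same flask. The alkyl silyl ether is stable to the soft thiolate and to aqueous hydroxide at moderate temperature.

Step 8
Reactants: 12 3-[(6S)-6-(tert-butyldimethylsilyloxy)-4-hydroxy-2,5,5-trimethyl-5,6,7,8-tetrahydronaphthalen-1-yl]propanoic acid
Product: 13 (2S,6'S)-6'-(tert-butyldimethylsilyloxy)-2',5',5'-trimethyl-5',6',7',8'-tetrahydro-3H,4'H-spiro[furan-2,1'-naphthalene]-4',5(4H)-dione (C9 spirolactone dienone)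
Conditions: PhI(OAc)2, (CF3)2CHOH/CH2Cl2, 0 °C
Reagents that add atoms: none
Why: Ligand exchange puts the phenol oxygen on trivalent iodine, loss of iodobenzene makes the ring electrophilic at the para carbon C9, and the carboxylate of the propanoic arm adds there, leaving ring B as a cross-conjugated 2,5-cyclohexadienone (C6 ketone, C5=C10 and C7=C8). The closest known reaction type is the hypervalent-iodine oxidative para-spirolactonisation of 3-(4-hydroxyphenyl)propanoic acids. The lactone ring closes in the 5-exo-trig mode, O to C9, and this C9–O bond is the only skeletal bond made. Site selectivity is secured by the substrate: only C9 is within reach of the carboxylate for a five-membered ring, the ortho carbon C5 is substituted, and the fluorinated alcohol is too weakly nucleophilic to compete at C7 or C9. C9 becomes a stereocentre, but the arene is flat and C3 is too remote to bias the attack, so no element of the substrate controls it and 13 and its C9 epimer F1 should form in comparable amounts. What the step needs is therefore separability rather than facial selectivity: because C3 is a single enantiomer the two products are diastereomers and are parted by chromatography. F1 is not lost, since Zn in acetic acid should reduce it back to 12. Once 13 is in hand, its C9 oxygen directs the configuration of C8 and C10, and through them C5, C2 and C3.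

Step 9
Reactants: 13 C9 spirolactone dienone
Product: 14 3-[(1S,6S)-6-(tert-butyldimethylsilyloxy)-1-hydroxy-2,5,5-trimethyl-4-oxo-1,4,5,6,7,8-hexahydronaphthalen-1-yl]-N-methoxy-N-methylpropanamide
Conditions: MeNH(OMe)·HCl, iPrMgCl, THF, –20 to 0 °C; aq. NH4Cl
Reagents that add atoms: N,O-dimethylhydroxylamine hydrochloride, CNOC.Cl
Why: Lactone aminolysis by the magnesium amide formed in situ gives the Weinreb amide at C13 and frees C9–OH, the group that directs the next two steps. The reagent carries no transferable alkyl group, and the hindered cross-conjugated C6 carbonyl is less electrophilic than the lactone. The γ-hydroxy amide is kept away from strong acid, which would re-close the lactone.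

Step 10
Reactants: 14 hydroxy dienone Weinreb amide
Product: 15 3-[(1S,2R,6S)-6-(tert-butyldimethylsilyloxy)-1-hydroxy-2,5,5-trimethyl-4-oxo-1,2,3,4,5,6,7,8-octahydronaphthalen-1-yl]-N-methoxy-N-methylpropanamide
Conditions: H2 (1 atm), [Ir(cod)(PCy3)(py)]PF6 (cat.), CH2Cl2, 0 °C to rt
Reagents that add atoms: none
Why: Hydroxyl-directed homogeneous hydrogenation: the cationic iridium catalyst binds the allylic C9–OH and adds H2 to the trisubstituted C7=C8 bond from the hydroxyl face, so H8 is set cis to O9 (8α-methyl). The tetrasubstituted C5=C10 bond, shielded by the C4 methyls, should be left.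

Step 11
Reactants: 15 γ-hydroxy enone Weinreb amide
Product: 16 3-[(1S,2R,4aS,6S,8aS)-6-(tert-butyldimethylsilyloxy)-1-hydroxy-2,5,5,8a-tetramethyl-4-oxodecahydronaphthalen-1-yl]-N-methoxy-N-methylpropanamide
Conditions: Me3Al (excess), CH2Cl2, –78 °C to rt; aq. KNaC4H4O6; then DBU (cat.), CH2Cl2, rt
Reagents that add atoms: trimethylaluminium, C[Al](C)C
Why: Alkoxide-directed conjugate methylation of a γ-hydroxy enone: the C9 aluminium alkoxide holds the reagent on the hydroxyl face while a second Me3Al activates the C6 carbonyl, so methyl is transferred to C10 cis to O9 (C20 β). Protonation of the enolate at C5 from the face opposite C20, completed by base equilibration next to the C6 ketone, gives the trans ring fusion (H5 α).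

Step 12
Reactants: 16 C6 ketone (trans-decalone Weinreb amide)
Product: 17 3-[(1S,2R,4aS,6S,8aS)-6-(tert-butyldimethylsilyloxy)-1-hydroxy-2,5,5,8a-tetramethyl-4-(trifluoromethanesulfonyloxy)-1,2,4a,5,6,7,8,8a-octahydronaphthalen-1-yl]-N-methoxy-N-methylpropanamide
Conditions: KN(SiMe3)2 (2.2 equiv) added to 16 and PhNTf2, THF, –78 to –20 °C; aq. NH4Cl
Reagents that add atoms: N-phenylbis(trifluoromethanesulfonimide), O=S(=O)(N(c1ccccc1)S(=O)(=O)C(F)(F)F)C(F)(F)F
Why: Enol triflate formation under kinetic control: after deprotonation of C9–OH, the ketone is enolised at the C7 methylene rather than the hindered C5 methine, and O-sulfonylation gives the C6=C7 enol triflate. The amide α-protons are much less acidic than those of the ketone.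

Step 13
Reactants: 17 C6=C7 enol triflate
Product: 18 3-[(1S,2R,4aS,6S,8aS)-6-(tert-butyldimethylsilyloxy)-1-hydroxy-2,5,5,8a-tetramethyl-1,2,4a,5,6,7,8,8a-octahydronaphthalen-1-yl]-N-methoxy-N-methylpropanamide
Conditions: Pd(OAc)2 (cat.), PPh3, HCO2H, Bu3N, DMF, 60 °C
Reagents that add atoms: none
Why: Palladium-catalysed formate reduction of an enol triflate: oxidative addition to zerovalent palladium, exchange of triflate for formate, loss of CO2 and reductive elimination replace C6–OTf by C6–H.

Step 14
Reactants: 18 C6=C7 olefin
Product: 19 3-[(1S,2R,4aS,6S,8aS)-6-(tert-butyldimethylsilyloxy)-1-hydroxy-2,5,5,8a-tetramethyldecahydronaphthalen-1-yl]-N-methoxy-N-methylpropanamide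
Conditions: H2 (1 atm), Pd/C, EtOAc, rt
Reagents that add atoms: none
Why: Heterogeneous hydrogenation of the cis-disubstituted C6=C7 bond creates no stereocentre and completes removal of the C6 oxygen. The silyl ether, amide and tertiary alcohol are inert.

Step 15
Reactants: 19 C3 silyl ether
Product: 20 3-[(1S,2R,4aS,6S,8aS)-1,6-dihydroxy-2,5,5,8a-tetramethyldecahydronaphthalen-1-yl]-N-methoxy-N-methylpropanamide
Conditions: Bu4NF, THF, 50 °C; aq. NH4Cl
Reagents that add atoms: none
Why: Fluoride desilylation of the C3 silyl ether. The C3 stereocentre has served its purpose as reference for C9 and is unmasked for oxidation.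

Step 16
Reactants: 20 C3,C9 diol
Product: 21 3-[(1S,2R,4aR,8aS)-1-hydroxy-2,5,5,8a-tetramethyl-6-oxodecahydronaphthalen-1-yl]-N-methoxy-N-methylpropanamide
Conditions: DMP (1,1,1-triacetoxy-1,1-dihydro-1,2-benziodoxol-3(1H)-one), NaHCO3, CH2Cl2, rt
Reagents that add atoms: none
Why: Oxidation of the secondary C3 alcohol to the ketone by the buffered pentavalent iodine reagent; the tertiary C9–OH cannot be oxidised.

Step 17
Reactants: 21 C3 ketone
Product: 22 3-[(1S,2R,4aS,8aS)-1-hydroxy-2,5,5,8a-tetramethyl-6-(trifluoromethanesulfonyloxy)-1,2,3,4,4a,5,8,8a-octahydronaphthalen-1-yl]-N-methoxy-N-methylpropanamide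
Conditions: KN(SiMe3)2 (2.2 equiv) added to 21 and PhNTf2, THF, –78 to –20 °C; aq. NH4Cl
Reagents that add atoms: N-phenylbis(trifluoromethanesulfonimide), O=S(=O)(N(c1ccccc1)S(=O)(=O)C(F)(F)F)C(F)(F)F
Why: Enol triflate formation: the C3 ketone can enolise only toward C2 because C4 is quaternary, so the C2=C3 enol triflate forms as a single regioisomer.

Step 18
Reactants: 22 C2=C3 enol triflate
Product: 23 3-[(1S,2R,4aS,8aS)-1-hydroxy-2,5,5,8a-tetramethyl-1,2,3,4,4a,5,8,8a-octahydronaphthalen-1-yl]-N-methoxy-N-methylpropanamide
Conditions: Pd(OAc)2 (cat.), PPh3, HCO2H, Bu3N, DMF, 60 °C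
Reagents that add atoms: none
Why: The same palladium-catalysed formate reduction as in step 13. It places the olefin exactly at C2=C3 without the cationic conditions that cause ring contraction when a C3 leaving group is eliminated next to the C4 gem-dimethyl group.

Step 19
Reactants: 23 C2=C3 olefin Weinreb amide
Product: 24 4-[(1S,2R,4aS,8aS)-1-hydroxy-2,5,5,8a-tetramethyl-1,2,3,4,4a,5,8,8a-octahydronaphthalen-1-yl]butan-2-one
Conditions: MeMgBr (excess), THF, 0 °C; aq. NH4Cl
Reagents that add atoms: methylmagnesium bromide, C[Mg]Br
Why: Weinreb ketone synthesis: addition of the Grignard reagent stops at the chelated tetrahedral intermediate, which gives the methyl ketone on work-up. The product is expected to equilibrate with its cyclic hemiketal formed with C9–OH.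

Step 20
Reactants: 24 methyl ketone
Product: 25 methyl (2E)-5-[(1S,2R,4aS,8aS)-1-hydroxy-2,5,5,8a-tetramethyl-1,2,3,4,4a,5,8,8a-octahydronaphthalen-1-yl]-3-methylpent-2-enoate
Conditions: (MeO)2P(O)CH2CO2Me (excess over base), NaH, THF, 0 °C to reflux
Reagents that add atoms: trimethyl phosphonoacetate, COC(=O)CP(=O)(OC)OC
Why: Horner–Wadsworth–Emmons olefination of the methyl ketone, through the open form of the hemiketal, should favour the E enoate with the ester trans to the larger C12 substituent; the geometric isomers are separable. The phosphonate is kept in excess over NaH so that the C9 alkoxide, which could add to C13 of the new enoate, is not formed.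

Step 21
Reactants: 25 diene ester
Product: 26 methyl (2E)-5-[(1S,2R,4aS,6S,7R,8aS)-1,6,7-trihydroxy-2,5,5,8a-tetramethyldecahydronaphthalen-1-yl]-3-methylpent-2-enoate
Conditions: OsO4 (cat.), NMO, acetone/H2O, 0 °C to rt
Reagents that add atoms: osmium tetroxide, O=[Os](=O)(=O)=O; N-methylmorpholine N-oxide, C[N+]1([O-])CCOCC1; water, O
Why: Catalytic dihydroxylation (Upjohn conditions): OsO4 adds suprafacially to the electron-richer ring olefin from the α face, opposite the axial C20 and 4β methyl groups, giving the cis-2α,3α-diol. The trisubstituted, ester-conjugated C13=C14 bond is deactivated toward the electrophilic oxidant.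

## Compound list

1 | 4-bromo-3,5-dimethylanisole | COc1cc(C)c(Br)c(C)c1 | starting material
2 | 2-bromo-1-(bromomethyl)-5-methoxy-3-methylbenzene | COc1cc(C)c(Br)c(CBr)c1 | intermediate
3 | prenyl chloride (1-chloro-3-methylbut-2-ene) | CC(C)=CCCl | starting material
4 | [(2-bromo-5-methoxy-3-methylphenyl)methyl]magnesium bromide | COc1cc(C)c(Br)c(C[Mg]Br)c1 | intermediate
5 | 2-bromo-5-methoxy-1-methyl-3-(4-methylpent-3-en-1-yl)benzene | COc1cc(C)c(Br)c(CCC=C(C)C)c1 | intermediate
6 | (3-ethoxy-3-oxopropyl)zinc bromide | CCOC(=O)CC[Zn]Br | starting material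
7 | ethyl 3-[4-methoxy-2-methyl-6-(4-methylpent-3-en-1-yl)phenyl]propanoate | CCOC(=O)CCc1c(C)cc(OC)cc1CCC=C(C)C | intermediate
8 | ethyl 3-[2-{2-[(2S)-3,3-dimethyloxiran-2-yl]ethyl}-4-methoxy-6-methylphenyl]propanoate | CCOC(=O)CCc1c(C)cc(OC)cc1CC[C@@H]1OC1(C)C | intermediate
9 | ethyl 3-[(6S)-6-hydroxy-4-methoxy-2,5,5-trimethyl-5,6,7,8-tetrahydronaphthalen-1-yl]propanoate | CCOC(=O)CCc1c(C)cc(OC)c2c1CC[C@H](O)C2(C)C | intermediate
10 | ethyl 3-[(6S)-6-(tert-butyldimethylsilyloxy)-4-methoxy-2,5,5-trimethyl-5,6,7,8-tetrahydronaphthalen-1-yl]propanoate | CCOC(=O)CCc1c(C)cc(OC)c2c1CC[C@H](O[Si](C)(C)C(C)(C)C)C2(C)C | intermediate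
11 | ethyl 3-[(6S)-6-(tert-butyldimethylsilyloxy)-4-hydroxy-2,5,5-trimethyl-5,6,7,8-tetrahydronaphthalen-1-yl]propanoate | CCOC(=O)CCc1c(C)cc(O)c2c1CC[C@H](O[Si](C)(C)C(C)(C)C)C2(C)C | intermediate
12 | 3-[(6S)-6-(tert-butyldimethylsilyloxy)-4-hydroxy-2,5,5-trimethyl-5,6,7,8-tetrahydronaphthalen-1-yl]propanoic acid | OC(=O)CCc1c(C)cc(O)c2c1CC[C@H](O[Si](C)(C)C(C)(C)C)C2(C)C | intermediate
13 | (2S,6'S)-6'-(tert-butyldimethylsilyloxy)-2',5',5'-trimethyl-5',6',7',8'-tetrahydro-3H,4'H-spiro[furan-2,1'-naphthalene]-4',5(4H)-dione | O=C1CC[C@]2(O1)C(C)=CC(=O)C3=C2CC[C@H](O[Si](C)(C)C(C)(C)C)C3(C)C | intermediate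
14 | 3-[(1S,6S)-6-(tert-butyldimethylsilyloxy)-1-hydroxy-2,5,5-trimethyl-4-oxo-1,4,5,6,7,8-hexahydronaphthalen-1-yl]-N-methoxy-N-methylpropanamide | CON(C)C(=O)CC[C@]1(O)C(C)=CC(=O)C2=C1CC[C@H](O[Si](C)(C)C(C)(C)C)C2(C)C | intermediate
15 | 3-[(1S,2R,6S)-6-(tert-butyldimethylsilyloxy)-1-hydroxy-2,5,5-trimethyl-4-oxo-1,2,3,4,5,6,7,8-octahydronaphthalen-1-yl]-N-methoxy-N-methylpropanamide | CON(C)C(=O)CC[C@]1(O)[C@H](C)CC(=O)C2=C1CC[C@H](O[Si](C)(C)C(C)(C)C)C2(C)C | intermediate
16 | 3-[(1S,2R,4aS,6S,8aS)-6-(tert-butyldimethylsilyloxy)-1-hydroxy-2,5,5,8a-tetramethyl-4-oxodecahydronaphthalen-1-yl]-N-methoxy-N-methylpropanamide | CON(C)C(=O)CC[C@]1(O)[C@H](C)CC(=O)[C@H]2C(C)(C)[C@@H](O[Si](C)(C)C(C)(C)C)CC[C@@]21C | intermediate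
17 | 3-[(1S,2R,4aS,6S,8aS)-6-(tert-butyldimethylsilyloxy)-1-hydroxy-2,5,5,8a-tetramethyl-4-(trifluoromethanesulfonyloxy)-1,2,4a,5,6,7,8,8a-octahydronaphthalen-1-yl]-N-methoxy-N-methylpropanamide | CON(C)C(=O)CC[C@]1(O)[C@H](C)C=C(OS(=O)(=O)C(F)(F)F)[C@H]2C(C)(C)[C@@H](O[Si](C)(C)C(C)(C)C)CC[C@@]21C | intermediate
18 | 3-[(1S,2R,4aS,6S,8aS)-6-(tert-butyldimethylsilyloxy)-1-hydroxy-2,5,5,8a-tetramethyl-1,2,4a,5,6,7,8,8a-octahydronaphthalen-1-yl]-N-methoxy-N-methylpropanamide | CON(C)C(=O)CC[C@]1(O)[C@H](C)C=C[C@H]2C(C)(C)[C@@H](O[Si](C)(C)C(C)(C)C)CC[C@@]21C | intermediate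
19 | 3-[(1S,2R,4aS,6S,8aS)-6-(tert-butyldimethylsilyloxy)-1-hydroxy-2,5,5,8a-tetramethyldecahydronaphthalen-1-yl]-N-methoxy-N-methylpropanamide | CON(C)C(=O)CC[C@]1(O)[C@H](C)CC[C@H]2C(C)(C)[C@@H](O[Si](C)(C)C(C)(C)C)CC[C@@]21C | intermediate
20 | 3-[(1S,2R,4aS,6S,8aS)-1,6-dihydroxy-2,5,5,8a-tetramethyldecahydronaphthalen-1-yl]-N-methoxy-N-methylpropanamide | CON(C)C(=O)CC[C@]1(O)[C@H](C)CC[C@H]2C(C)(C)[C@@H](O)CC[C@@]21C | intermediate
21 | 3-[(1S,2R,4aR,8aS)-1-hydroxy-2,5,5,8a-tetramethyl-6-oxodecahydronaphthalen-1-yl]-N-methoxy-N-methylpropanamide | CON(C)C(=O)CC[C@]1(O)[C@H](C)CC[C@H]2C(C)(C)C(=O)CC[C@@]21C | intermediate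
22 | 3-[(1S,2R,4aS,8aS)-1-hydroxy-2,5,5,8a-tetramethyl-6-(trifluoromethanesulfonyloxy)-1,2,3,4,4a,5,8,8a-octahydronaphthalen-1-yl]-N-methoxy-N-methylpropanamide | CON(C)C(=O)CC[C@]1(O)[C@H](C)CC[C@H]2C(C)(C)C(OS(=O)(=O)C(F)(F)F)=CC[C@@]21C | intermediate
23 | 3-[(1S,2R,4aS,8aS)-1-hydroxy-2,5,5,8a-tetramethyl-1,2,3,4,4a,5,8,8a-octahydronaphthalen-1-yl]-N-methoxy-N-methylpropanamide | CON(C)C(=O)CC[C@]1(O)[C@H](C)CC[C@H]2C(C)(C)C=CC[C@@]21C | intermediate
24 | 4-[(1S,2R,4aS,8aS)-1-hydroxy-2,5,5,8a-tetramethyl-1,2,3,4,4a,5,8,8a-octahydronaphthalen-1-yl]butan-2-one | CC(=O)CC[C@]1(O)[C@H](C)CC[C@H]2C(C)(C)C=CC[C@@]21C | intermediate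
25 | methyl (2E)-5-[(1S,2R,4aS,8aS)-1-hydroxy-2,5,5,8a-tetramethyl-1,2,3,4,4a,5,8,8a-octahydronaphthalen-1-yl]-3-methylpent-2-enoate | COC(=O)/C=C(\C)CC[C@]1(O)[C@H](C)CC[C@H]2C(C)(C)C=CC[C@@]21C | intermediate
26 | methyl (2E)-5-[(1S,2R,4aS,6S,7R,8aS)-1,6,7-trihydroxy-2,5,5,8a-tetramethyldecahydronaphthalen-1-yl]-3-methylpent-2-enoate | COC(=O)/C=C(\C)CC[C@]1(O)[C@H](C)CC[C@H]2C(C)(C)[C@H](O)[C@H](O)C[C@@]21C | target

## Step count and least certain steps

Total step count: 21. Longest linear sequence: 21 steps (1 to 26); 3 and 6 are bought.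

**Step 8 (key step).**
- What may go wrong: there is no facial discrimination at C9, and the two C9 epimers may resolve poorly on chromatography, because the only other stereocentre, C3, is remote. A second concern is capture of the dienyl cation by solvent, or acid-induced rearrangement of the dienone to a phenol.
- Fallback (separation deferred): it sets out from the unseparated oxidation product of 12, that is 13 together with the C9-epimeric spirolactone F1. The mixture is taken through steps 9 to 11. F1 then gives the epimeric hydroxy dienone amide F2, the epimeric enone F3 and the decalone F4. In F4 the four ring B centres are mirror-related to those of 16 while C3 is unchanged, so its silyloxy group is axial where that of 16 is equatorial. This difference should allow separation, and the route is rejoined at 16.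
- Recycling: where separation at the dienone stage works, F1 is returned to 12 by reductive rearomatisation with Zn in AcOH.

**Step 11.**
- What may go wrong: methyl transfer may fail at the tetrasubstituted β-carbon C10, which sits between the carbinol carbon C9 and C5 next to the C4 gem-dimethyl group. Competing processes are 1,2-addition to the C6 carbonyl and simple recovery of 15.
- Fallback (silicon-tethered radical delivery, known chemistry): it sets out from 15. Silylation of C9–OH with BrCH2SiMe2Cl and imidazole gives the (bromomethyl)dimethylsilyl ether F5. Bu3SnH with AIBN generates the α-silyl radical, which adds 5-exo to C10 and, after hydrogen transfer to C5, gives the cyclic siloxane ketone F6. KOtBu in wet DMSO then cleaves the Si–C and Si–O bonds, leaving C20 as a methyl group and C9–OH free, and equilibrates C5. The route is rejoined at 16.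

**Step 10.**
- What may go wrong: hydrogen may be delivered to the wrong face if the amide carbonyl of the α-oriented chain, and not C9–OH, anchors the catalyst. Over-reduction of C5=C10 is also possible.
- Fallback (steric control before lactone opening): it sets out from 13. Hydrogenation over Rh/Al2O3 in EtOAc should add hydrogen to C7=C8 from the face of the small lactone oxygen rather than that of the C11 methylene, giving the dihydro spirolactone F7. Opening with the magnesium amide as in step 9 then rejoins the route at 15.

**Step 20.**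
- What may go wrong: E selectivity may be incomplete, and the C9 alkoxide may add to C13 of the enoate if the medium becomes too basic.
- Fallback (stereospecific carbometalation): it sets out from 23. Reduction of the Weinreb amide with iBu2AlH gives the aldehyde F8, which is expected as its lactol. Seyferth–Gilbert homologation with dimethyl (1-diazo-2-oxopropyl)phosphonate, K2CO3 and MeOH gives the terminal alkyne F9. Methylalumination with Me3Al and Cp2ZrCl2, then ClCO2Me, gives the E enoate only by syn addition. The route is rejoined at 25.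

**Step 21.**
- What may go wrong: chemoselectivity may be lost, with osmylation of C13=C14 besides C2=C3, or α-face selectivity may be incomplete.
- Fallback (dihydroxylation before the enoate exists): it sets out from 23. OsO4 with NMO gives the triol amide F10. 2,2-Dimethoxypropane with pyridinium p-toluenesulfonate gives the 2,3-acetonide F11. MeMgBr gives the acetonide methyl ketone F12. Olefination as in step 20 gives the acetonide enoate F13. Aqueous AcOH removes the acetonide, and the route comes back at 26.

## Further compounds

F1 | step 8 | C9 epimer of 13, (2R,6'S)-spirolactone dienone | O=C1CC[C@@]2(O1)C(C)=CC(=O)C3=C2CC[C@H](O[Si](C)(C)C(C)(C)C)C3(C)C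
F2 | step 8 | C9 epimer of 14 (hydroxy dienone Weinreb amide) | CON(C)C(=O)CC[C@@]1(O)C(C)=CC(=O)C2=C1CC[C@H](O[Si](C)(C)C(C)(C)C)C2(C)C
F3 | step 8 | diastereomer of 15 with C8 and C9 inverted | CON(C)C(=O)CC[C@@]1(O)[C@@H](C)CC(=O)C2=C1CC[C@H](O[Si](C)(C)C(C)(C)C)C2(C)C
F4 | step 8 | diastereomer of 16 with C5, C8, C9 and C10 inverted (3-silyloxy axial) | CON(C)C(=O)CC[C@@]1(O)[C@@H](C)CC(=O)[C@@H]2C(C)(C)[C@@H](O[Si](C)(C)C(C)(C)C)CC[C@]21C
F5 | step 11 | C9 O-(bromomethyl)dimethylsilyl ether of 15 | CON(C)C(=O)CC[C@]1(O[Si](C)(C)CBr)[C@H](C)CC(=O)C2=C1CC[C@H](O[Si](C)(C)C(C)(C)C)C2(C)C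
F6 | step 11 | cyclic siloxane ketone (C20 methylene joins C10 and the silicon on O9) | CON(C)C(=O)CC[C@]1(O[Si](C)(C)C3)[C@H](C)CC(=O)[C@H]2C(C)(C)[C@@H](O[Si](C)(C)C(C)(C)C)CC[C@@]213
F7 | step 10 | 7,8-dihydro spirolactone enone (8α-methyl) | O=C1CC[C@]2(O1)[C@H](C)CC(=O)C3=C2CC[C@H](O[Si](C)(C)C(C)(C)C)C3(C)C
F8 | step 20 | 3-[(1S,2R,4aS,8aS)-1-hydroxy-2,5,5,8a-tetramethyl-1,2,3,4,4a,5,8,8a-octahydronaphthalen-1-yl]propanal (open form of the lactol) | O=CCC[C@]1(O)[C@H](C)CC[C@H]2C(C)(C)C=CC[C@@]21C
F9 | step 20 | (1S,2R,4aS,8aS)-1-(but-3-yn-1-yl)-2,5,5,8a-tetramethyl-1,2,3,4,4a,5,8,8a-octahydronaphthalen-1-ol | C#CCC[C@]1(O)[C@H](C)CC[C@H]2C(C)(C)C=CC[C@@]21C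
F10 | step 21 | 2α,3α,9β-triol Weinreb amide | CON(C)C(=O)CC[C@]1(O)[C@H](C)CC[C@H]2C(C)(C)[C@H](O)[C@H](O)C[C@@]21C
F11 | step 21 | 2,3-acetonide of F10 | CON(C)C(=O)CC[C@]1(O)[C@H](C)CC[C@H]2C(C)(C)[C@@H]3OC(C)(C)O[C@@H]3C[C@@]21C
F12 | step 21 | acetonide methyl ketone | CC(=O)CC[C@]1(O)[C@H](C)CC[C@H]2C(C)(C)[C@@H]3OC(C)(C)O[C@@H]3C[C@@]21C
F13 | step 21 | 2,3-acetonide of 26 | COC(=O)/C=C(\C)CC[C@]1(O)[C@H](C)CC[C@H]2C(C)(C)[C@@H]3OC(C)(C)O[C@@H]3C[C@@]21C
A1 | alternative 1 | (1S,2R,4aS,6S,8aS)-6-(tert-butyldimethylsilyloxy)-2,5,5,8a-tetramethyl-1-[2-(2-methyl-1,3-dioxolan-2-yl)ethyl]decahydronaphthalen-1-ol | CC4(OCCO4)CC[C@]1(O)[C@H](C)CC[C@H]2C(C)(C)[C@@H](O[Si](C)(C)C(C)(C)C)CC[C@@]21C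
A2 | alternative 1 | ring A seco-ketone, 1-[(1S,2S,4S)-2-(but-3-en-1-yl)-4-(tert-butyldimethylsilyloxy)-1,3,3-trimethylcyclohexyl]-3-(2-methyl-1,3-dioxolan-2-yl)propan-1-one | CC1(OCCO1)CCC(=O)[C@@]1(C)CC[C@H](O[Si](C)(C)C(C)(C)C)C(C)(C)[C@@H]1CCC=C
A3 | alternative 2 | cyclic siloxane 2-ketone with C20 bonded to C10 (side-chain ketone as dioxolane) | CC5(OCCO5)CC[C@]1(O[Si](C)(C)C3)[C@H](C)CC[C@H]2C(C)(C)CC(=O)C[C@@]213
A4 | alternative 2 | 20-nor 1(10)-en-2-one carrying the C9 O-(bromomethyl)dimethylsilyl ether (side-chain ketone as dioxolane) | CC1(OCCO1)CC[C@]2(O[Si](C)(C)CBr)[C@H](C)CC[C@H]3C(C)(C)CC(=O)C=C23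
A5 | alternative 3 | methyl 9β-acetoxy-3β-(tert-butyldimethylsilyloxy)-8α-methyl 5-octalene-9-carboxylate cycloadduct | COC(=O)[C@]1(OC(C)=O)[C@H](C)CC=C2C(C)(C)[C@@H](O[Si](C)(C)C(C)(C)C)CC[C@@]21C
A6 | alternative 3 | tert-butyl{[(1S)-3-ethenyl-2,2,4-trimethylcyclohex-3-en-1-yl]oxy}dimethylsilane | C=CC1=C(C)CC[C@H](O[Si](C)(C)C(C)(C)C)C1(C)C
A7 | alternative 3 | methyl (2E)-2-acetoxybut-2-enoate | C/C=C(/OC(C)=O)C(=O)OC
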